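All runs are simulated with constants of no real substance; noise was put on by code.

The amounts were the same in gamma and zeta, 1.50 equivalents of coupling partner on the starting material, and so was the time, so temperature was the setting that parted the two flasks, and I judged them on a ladder of time scales.

| flask | starting material | coupling partner | temperature | remark | time |
|---|---|---|---|---|---|
| midnight | 0.17 M | 0.375 M | 24 °C | run made earlier |  |
| noon | 0.38 M | 0.375 M | 32 °C | run made earlier |  |
| gamma | 0.25 M | 0.375 M | 35 °C |  | 15 min |
| zeta | 0.25 M | 0.375 M | 20 °C |  | 15 min |

| run | time / min | target / % |
|---|---|---|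
| midnight | 3.00 | 50.2 |
| midnight | 6.00 | 56.4 |
| midnight | 10.0 | 51.0 |
| midnight | 12.0 | 47.1 |
| noon | 0.833 | 29.8 |
| noon | 2.00 | 41.5 |
| noon | 4.00 | 40.2 |
| noon | 6.00 | 33.1 |

(standard deviation of a reading: 1 percentage point)

- which of the two there is more of at the end, gamma (over-reaction product / target)
- which of the two there is more of at the end, zeta (over-reaction product / target)
- amount of target at the end, in percent of the starting material charged, gamma
- amount of target at the end, in percent of the starting material charged, zeta

- a reading or a percentage of target counts all its forms, free or not

I carried one quantity, the loss constant: the fraction of the standing target that goes per minute. My first answer came from a falling tail read as if no target were being made, which in noon gave 0.0972 min⁻¹. But my making rates said starting material was still feeding target there, so I went round once more. The first reading of each run gave a making rate: 0.232 min⁻¹ in midnight, taken as pseudo-first-order with partner in excess, and 0.510 min⁻¹ in noon, taken as second-order on a nearly equal charge. In noon this put back a feed of 0.0405 min⁻¹ of the charge across the tail. Adding the feed to the observed fall, I read loss constants of 0.0765 min⁻¹ in midnight and 0.207 min⁻¹ in noon, which is more than the first answer.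

As I read them, from 24 °C to 32 °C the loss constant grew 2.71-fold, faster than making per unit of partner, which grew 1.67-fold. I carried both to the new temperatures at the same growth per degree, with partner taken at its level when half the starting material was used. Gamma got 0.301 min⁻¹, its loss constant, and a making rate of 0.407 min⁻¹. Zeta got 0.0465 min⁻¹ and 0.155 min⁻¹.

The ladder, fastest first, read: making in gamma 2.46 min, loss in gamma 3.32 min, making in zeta 6.45 min, the run 15 min, loss in zeta 21.5 min. So I expected gamma to pass both of its rungs well inside the run, while zeta should make its target and keep much of it. Making followed by loss in series gave me 3.34% of target in gamma and 57.1% in zeta, with over-reaction product ahead in gamma and target ahead in zeta.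

The forecast said 11% for gamma, against my 3.34%, and 57% for zeta, with over-reaction product ahead in gamma and target ahead in zeta: “Its loss therefore seems not to need partner.”

Gamma gave 4.13% of target against 94.9% of over-reaction product, and zeta gave 51.8% of target against 35.6%.

    intermediate B → target (k = 0.00750 s⁻¹, Ea = 81.0 kJ mol⁻¹)
    2 starting material → homo dimer (k = 1.70 × 10⁻⁵ M⁻¹ s⁻¹, Ea = 77.0 kJ mol⁻¹)
    starting material ⇌ intermediate A (K = 0.460, k = 0.00680 s⁻¹, Ea = 89.0 kJ mol⁻¹, ΔH = −26.0 kJ mol⁻¹)
    crystals ⇌ target, rate k4*(cs4 - [target]) while solid is left; crystals form when [target] > cs4 (solubility = 0.190 M, k = 0.330 s⁻¹)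
    starting material + coupling partner ⇌ intermediate B (K = 7.90 M⁻¹, k = 0.00130 M⁻¹ s⁻¹, Ea = 78.0 kJ mol⁻¹, ΔH = −28.0 kJ mol⁻¹)
    starting material + coupling partner → target (k = 0.0150 M⁻¹ s⁻¹, Ea = 44.0 kJ mol⁻¹)
    target → over-reaction product (k = 8.20 × 10⁻⁴ s⁻¹, Ea = 87.0 kJ mol⁻¹)
    (constants at 20 °C)

The main reason gamma held so little target was the turning of target into over-reaction product: with that step struck out, the same flask stands at 99.0% of target instead of 4.13%. Applied to the logarithmic mean of gamma's target after 7.50 min, my loss constant gives a gain in over-reaction product of 24 percentage points, and gamma gained 22 points. Over the same stretch in zeta, 0.0465 min⁻¹ gives 19 points, and zeta gained 20 points.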